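**Plan**
- Retrosynthetic cuts, in order: the two O–Si bonds; then C4a–C4 of the tetralin, which opens to an (E)-C3=C4 alkene with Br on C4a; then C4–C1′ (Heck); then C1–C2 (allylboration).
- Forward: both arenes are bought intact. The chain is joined C1–C2 first, then C4–C1′. The only ring made (C1–C2–C3–C4–C4a–C8a) closes in the penultimate step.
- Enabling feature: C4 is attached to C1′ of the naphthalene, so Ni–H adds to C3=C4 and places Ni on C4 as an η3-naphthylmethyl unit (C4–C1′–C2′). C4a lies between C5–OMe and C8a. A cationic closure would avoid this site and go to C8, para to OMe, so C4a carries Br from the start.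
- One event then forms the most hindered bond, the ring and the C4 stereocentre.
- Stereochemistry: C1 (S) comes from a chiral-phosphoric-acid allylboration and C4 (S) from the chiral ligand on Ni. The product is the cis-(1S,4S) isomer.

Key step: step 6

Assumption: 8-methoxynaphthalen-1-ol (1) is taken as a catalogue compound. C1–C8a number the tetralin and primed numbers the naphthalene of the target, which reads from the SMILES as cis-(1S,4S).

Step 1
Reactants: 1 8-methoxynaphthalen-1-ol
Product: 2 4-iodo-8-methoxynaphthalen-1-ol
Conditions: NIS (1.0 equiv), TFA (10 mol %), MeCN, −20 to 0 °C, dark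
Reagents that add atoms: N-iodosuccinimide O=C1CCC(=O)N1I
Why: Electrophilic aromatic iodination should go para to the free OH (C4), because the OH, hydrogen-bonded to the peri OMe, is the stronger donor and C4 is the most nucleophilic site of a 1-naphthol; no stereocentre is formed.

Step 2
Reactants: 2 4-iodo-8-methoxynaphthalen-1-ol
Product: 3 [(4-iodo-8-methoxynaphthalen-1-yl)oxy]triisopropylsilane
Conditions: TIPSOTf, 2,6-lutidine, CH2Cl2, 0 °C to rt
Reagents that add atoms: triisopropylsilyl trifluoromethanesulfonate CC(C)[Si](C(C)C)(C(C)C)OS(=O)(=O)C(F)(F)F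
Why: O-silylation with the reactive triflate should overcome the peri hindrance and give an aryl silyl ether that survives the mild bases of steps 5 and 6.

Step 3
Reactants: 4 2-bromo-3-methoxybenzaldehyde; 5 allylboronic acid pinacol ester
Product: 7 (S)-1-(2-bromo-3-methoxyphenyl)but-3-en-1-ol, via O-boryl ether 6 (not isolated)
Conditions: (S)-TRIP phosphoric acid (5 mol %), toluene, −30 °C; aqueous work-up
Reagents that add atoms: none
Why: Chiral-phosphoric-acid-catalysed allylboration through a closed chair transition state, in which the (S)-acid should direct Si-face attack (mirror image of the (R)-acid/benzaldehyde case) and so set C1 as S.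

Step 4
Reactants: 7 (S)-1-(2-bromo-3-methoxyphenyl)but-3-en-1-ol
Product: 8 (S)-{[1-(2-bromo-3-methoxyphenyl)but-3-en-1-yl]oxy}(tert-butyl)dimethylsilane
Conditions: TBSCl, imidazole, DMF, rt
Reagents that add atoms: tert-butyldimethylsilyl chloride CC(C)(C)[Si](C)(C)Cl
Why: Standard O-silylation leaves C1 untouched and later prevents Pd–H or Ni–H chain walking from ending in a ketone.

Step 5
Reactants: 3 [(4-iodo-8-methoxynaphthalen-1-yl)oxy]triisopropylsilane; 8 (S)-{[1-(2-bromo-3-methoxyphenyl)but-3-en-1-yl]oxy}(tert-butyl)dimethylsilane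
Product: 9 (S,E)-{[1-(2-bromo-3-methoxyphenyl)-4-(5-methoxy-4-triisopropylsilyloxynaphthalen-1-yl)but-3-en-1-yl]oxy}(tert-butyl)dimethylsilane
Conditions: Pd(OAc)2 (5 mol %), n-Bu4NCl, NaHCO3, DMF, 60 °C
Reagents that add atoms: none
Why: Mizoroki–Heck reaction in which the C–I bond of 3 should add to ligand-free Pd well before the doubly ortho-flanked C–Br of 8, the naphthyl group goes to the terminal carbon, and β-hydride loss of the benzylic H gives the conjugated E alkene.

Step 6
Reactants: 9 (S,E)-{[1-(2-bromo-3-methoxyphenyl)-4-(5-methoxy-4-triisopropylsilyloxynaphthalen-1-yl)but-3-en-1-yl]oxy}(tert-butyl)dimethylsilane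
Product: 10 tert-butyl{[(1S,4S)-5-methoxy-4-(5-methoxy-4-triisopropylsilyloxynaphthalen-1-yl)-1,2,3,4-tetrahydronaphthalen-1-yl]oxy}dimethylsilane
Conditions: NiBr2·glyme (10 mol %), chiral 2,2′-bis(imidazoline) ligand (12 mol %, antipode leading to 4S), (MeO)2MeSiH, Na2CO3, NaI (20 mol %), DMA–THF, 25 °C, 0.02 M
Reagents that add atoms: none
Why: Proposed new method: a ligated Ni–H (from Ni halide, silane and base) adds reversibly across C3=C4 with H to C3 and Ni to C4, where it is held as an η3-naphthylmethyl unit over C4–C1′–C2′; this benzyl–Ni(I) then cleaves the nearby C4a–Br bond intramolecularly, and C(sp3)–C(sp2) reductive elimination from the seven-membered Ni(III) metallacycle forms C4a–C4. The closest known reaction type is the intermolecular NiH-catalysed enantioselective reductive hydroarylation of vinylarenes with aryl halides to 1,1-diarylalkanes, extended here to a ring closure on a β-alkyl 1-vinylnaphthalene. The six-membered carbocycle closes in a formally 6-endo sense with respect to the alkene, which is allowed because the C–C bond arises by reductive elimination and not by carbometallation. At C4 the two benzyl–Ni epimers should interconvert by β-hydride elimination/re-insertion and Ni–C homolysis, so the chiral ligand selects the one giving 4S; the preset C1 (S) centre is 1,4-remote with little intrinsic bias and should not override the ligand, so the cis-(1S,4S) product is expected. The step needs hydrometallation to precede aryl–Ni formation, since an aryl–Ni species would close 5-exo onto C3 to an indane; this is secured by a bromide (not an iodide) flanked by C5–OMe and C8a, by fast reversible Ni–H insertion and by dilution, while the C1 silyl ether blocks isomerisation to a ketone.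

Step 7
Reactants: 10 tert-butyl{[(1S,4S)-5-methoxy-4-(5-methoxy-4-triisopropylsilyloxynaphthalen-1-yl)-1,2,3,4-tetrahydronaphthalen-1-yl]oxy}dimethylsilane
Product: 11 (1S,4S)-4-(4-hydroxy-5-methoxynaphthalen-1-yl)-5-methoxy-1,2,3,4-tetrahydronaphthalen-1-ol
Conditions: TBAF, AcOH (1:1), THF, 0 °C to rt, under argon
Reagents that add atoms: none
Why: Fluoride-mediated desilylation removes both silyl groups in one operation, the acetic acid buffer keeps the naphthol protonated against aerial oxidation, and neither stereocentre is touched.

**Compound list**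
1 | 8-methoxynaphthalen-1-ol | COc1cccc2cccc(O)c12 | starting material
2 | 4-iodo-8-methoxynaphthalen-1-ol | COc1cccc2c(I)ccc(O)c12 | intermediate
3 | [(4-iodo-8-methoxynaphthalen-1-yl)oxy]triisopropylsilane | COc1cccc2c(I)ccc(O[Si](C(C)C)(C(C)C)C(C)C)c12 | intermediate
4 | 2-bromo-3-methoxybenzaldehyde | COc1cccc(C=O)c1Br | starting material
5 | allylboronic acid pinacol ester | C=CCB1OC(C)(C)C(C)(C)O1 | starting material
6 | (S)-2-{[1-(2-bromo-3-methoxyphenyl)but-3-en-1-yl]oxy}-4,4,5,5-tetramethyl-1,3,2-dioxaborolane | COc1cccc([C@@H](OB2OC(C)(C)C(C)(C)O2)CC=C)c1Br | intermediate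
7 | (S)-1-(2-bromo-3-methoxyphenyl)but-3-en-1-ol | COc1cccc([C@@H](O)CC=C)c1Br | intermediate
8 | (S)-{[1-(2-bromo-3-methoxyphenyl)but-3-en-1-yl]oxy}(tert-butyl)dimethylsilane | COc1cccc([C@@H](O[Si](C)(C)C(C)(C)C)CC=C)c1Br | intermediate
9 | (S,E)-{[1-(2-bromo-3-methoxyphenyl)-4-(5-methoxy-4-triisopropylsilyloxynaphthalen-1-yl)but-3-en-1-yl]oxy}(tert-butyl)dimethylsilane | COc1cccc([C@@H](O[Si](C)(C)C(C)(C)C)C/C=C/c2ccc(O[Si](C(C)C)(C(C)C)C(C)C)c3c(OC)cccc23)c1Br | intermediate
10 | tert-butyl{[(1S,4S)-5-methoxy-4-(5-methoxy-4-triisopropylsilyloxynaphthalen-1-yl)-1,2,3,4-tetrahydronaphthalen-1-yl]oxy}dimethylsilane | COc1cccc2c1[C@H](c1ccc(O[Si](C(C)C)(C(C)C)C(C)C)c3c(OC)cccc13)CC[C@@H]2O[Si](C)(C)C(C)(C)C | intermediate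
11 | (1S,4S)-4-(4-hydroxy-5-methoxynaphthalen-1-yl)-5-methoxy-1,2,3,4-tetrahydronaphthalen-1-ol | COc1cccc2c1[C@H](c1ccc(O)c3c(OC)cccc13)CC[C@@H]2O | target

Total steps: 7. Longest linear sequence: 5 steps (4 → 7 → 8 → 9 → 10 → 11; the branch from 1 is equally long).

**Steps most likely to fail**

Step 6.
- What may go wrong: aryl–nickel may form ahead of hydrometallation and then close 5-exo by carbonickelation. The aryl bromide may simply be hydrodebrominated. The ligand may give weak facial control at C4.
- Fallback (known chemistry, from 9 back to 10): the event is split into two stereodefined operations. Copper-hydride-catalysed enantioselective hydroboration of the β-alkyl vinylarene 9 with pinacolborane (CuCl, NaOt-Bu, DTBM-SEGPHOS) should give the benzylic pinacol boronate F1, in which C4 already carries its configuration and no alkene is left for a 5-exo closure. An intramolecular stereoretentive Suzuki–Miyaura coupling of this secondary benzylic boronic ester with the C4a–Br bond (Pd2(dba)3, excess PPh3, Ag2O, DME, 80 °C) then forms the same C4a–C4 bond and gives 10.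

Step 5.
- What may go wrong: insertion of the peri-hindered naphthyl–palladium may be sluggish. The double bond may migrate out of conjugation. Oxidative addition may begin at the C–Br bond at the temperature required.
- Fallback (from 3 back to 9): the alkene is made by metathesis instead of arylation. Suzuki–Miyaura vinylation of 3 with potassium vinyltrifluoroborate (PdCl2(dppf), Cs2CO3, THF–H2O) should give the vinylnaphthalene F2. Cross metathesis of F2 with 8 (Hoveyda–Grubbs second-generation catalyst, CH2Cl2, reflux) should give the E alkene 9 without any Pd(0) near the aryl bromide.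

Step 1.
- What may go wrong: the electron-rich naphthol may dimerise oxidatively, or the iodonium source may attack C2 or C5.
- Fallback (from 1 back to 9, bypassing 2 and 3): the para position is fixed by oxidation level rather than by halogenation.
  - Teuber oxidation of 1 (Fremy's salt, aq. KH2PO4–acetone) should give 5-methoxy-1,4-naphthoquinone F3.
  - Dithionite reduction gives 5-methoxynaphthalene-1,4-diol F4.
  - The OH remote from the methoxy group is neither hydrogen-bonded nor peri-hindered, so it should be triflated selectively (PhNTf2, Et3N) to 4-hydroxy-5-methoxynaphthalen-1-yl triflate F5.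
  - Silylation with TIPSOTf gives the silylated triflate F6.
  - A Heck reaction of F6 with 8 (Pd(OAc)2, dppp, NaHCO3, DMF) rejoins the route at 9.

**Further compounds**
F1 | step 6 | tert-butyl{[(1S,4S)-1-(2-bromo-3-methoxyphenyl)-4-(5-methoxy-4-triisopropylsilyloxynaphthalen-1-yl)-4-(4,4,5,5-tetramethyl-1,3,2-dioxaborolan-2-yl)butyl]oxy}dimethylsilane | COc1cccc([C@@H](O[Si](C)(C)C(C)(C)C)CC[C@H](B2OC(C)(C)C(C)(C)O2)c2ccc(O[Si](C(C)C)(C(C)C)C(C)C)c3c(OC)cccc23)c1Br
F2 | step 5 | [(4-ethenyl-8-methoxynaphthalen-1-yl)oxy]triisopropylsilane | COc1cccc2c(C=C)ccc(O[Si](C(C)C)(C(C)C)C(C)C)c12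
F3 | step 1 | 5-methoxy-1,4-naphthoquinone | COc1cccc2C(=O)C=CC(=O)c12
F4 | step 1 | 5-methoxynaphthalene-1,4-diol | COc1cccc2c(O)ccc(O)c12
F5 | step 1 | 4-hydroxy-5-methoxynaphthalen-1-yl trifluoromethanesulfonate | COc1cccc2c(OS(=O)(=O)C(F)(F)F)ccc(O)c12
F6 | step 1 | 5-methoxy-4-triisopropylsilyloxynaphthalen-1-yl trifluoromethanesulfonate | COc1cccc2c(OS(=O)(=O)C(F)(F)F)ccc(O[Si](C(C)C)(C(C)C)C(C)C)c12
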